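**Retrosynthetic overview**

1. The dihydrofuran ring is cut at both bonds to the side-chain carbons at once (C3–C3a and O1–C2). The prenylated, gem-dimethylated acylphloroglucinol 7 serves as a C,O-1,3-bisnucleophile and the geraniol-derived 2,3-epoxy iodide 10 as a 1,2-biselectrophile. This compresses the presumed biosynthesis (C-geranylation, 2,3-epoxidation, 5-exo closure) into one step.
2. Enabling feature: C3a lies between the C4 ketone and the enol carbon C7a of the vinylogous acid O1–C7a=C7(acyl)–C6=O in the six-membered ring. Before alkylation it is therefore a doubly stabilised carbanion carbon with an enolate oxygen one atom away. C3, C2 and the carbinol carbon are C1–C3 of geraniol, so the epoxide oxygen becomes the tertiary hydroxyl.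
3. Trione 7: phloroglucinol, Friedel–Crafts acylation with (R)-2-methylbutanoyl chloride, dearomatising gem-dimethylation, C-prenylation.
4. Iodide 10: geraniol, Sharpless asymmetric epoxidation, iodination.
5. Ring order: the carbocycle is the phloroglucinol ring throughout (dearomatised in step 3); the dihydrofuran is the only ring closed, in the last step.

Key step: step 7

Remark: the 2-methylbutanoyl stereocentre is (R) as drawn, and enantiopure (R)-2-methylbutanoic acid is taken as commercially available. Compounds 5, 7 and 11 are each written as one enol tautomer.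

**Route**

Step 1
Reactants: 1 (2R)-2-methylbutanoic acid
Product: 2 (2R)-2-methylbutanoyl chloride
Conditions: (COCl)2, cat. DMF, CH2Cl2, 0 °C to rt; used crude
Reagents that add atoms: oxalyl chloride, O=C(Cl)C(=O)Cl
Why: Acid chloride formation through the chloroiminium (Vilsmeier-type) species is mild enough to leave the α-stereocentre untouched.

Step 2
Reactants: 2 (2R)-2-methylbutanoyl chloride; 3 phloroglucinol
Product: 4 (2R)-2-methyl-1-(2,4,6-trihydroxyphenyl)butan-1-one
Conditions: AlCl3 (3.5 equiv), PhNO2/CH2Cl2, 0 °C to 40 °C; aq. HCl
Reagents that add atoms: none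
Why: Friedel–Crafts C-acylation of the symmetric, threefold-activated arene should stop at the monoketone because the acyl group deactivates the ring, and the moderate temperature is chosen to keep the α-stereocentre from enolising.

Step 3
Reactants: 4 (2R)-2-methyl-1-(2,4,6-trihydroxyphenyl)butan-1-one
Product: 5 3,5-dihydroxy-4,4-dimethyl-2-[(2R)-2-methylbutanoyl]cyclohexa-2,5-dien-1-one
Conditions: NaOMe (4 equiv), MeI (2.5 equiv), MeOH, 0 °C to rt; aq. HCl
Reagents that add atoms: iodomethane, CI
Why: Alkylative dearomatisation of the phloroglucinol polyanion (double C-methylation at one ring carbon, a known route to acylfilicinic acids) should give the gem-dimethyl trione as the main product, with the anionic ring shielding the acyl α-hydrogen from exchange.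

Step 4
Reactants: 5 3,5-dihydroxy-4,4-dimethyl-2-[(2R)-2-methylbutanoyl]cyclohexa-2,5-dien-1-one; 6 prenyl bromide
Product: 7 3,5-dihydroxy-4,4-dimethyl-2-[(2R)-2-methylbutanoyl]-6-(3-methylbut-2-en-1-yl)cyclohexa-2,5-dien-1-one
Conditions: NaOMe (2.1 equiv), MeOH, 0 °C; 6 (1.0 equiv) added slowly; aq. HCl
Reagents that add atoms: none
Why: C-alkylation of the dianion of the vinylogous acid at its only remaining ring CH (soft allylic bromide in a protic solvent favours C over O), with slow addition of one equivalent holding back a second prenylation.

Step 5
Reactants: 8 geraniol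
Product: 9 [(2S,3S)-3-methyl-3-(4-methylpent-3-en-1-yl)oxiran-2-yl]methanol
Conditions: Ti(OiPr)4 (5 mol%), L-(+)-diethyl tartrate (7 mol%), t-BuOOH, 4 Å MS, CH2Cl2, −20 °C
Reagents that add atoms: tert-butyl hydroperoxide, CC(C)(C)OO
Why: Sharpless asymmetric epoxidation: the allylic hydroxyl binds titanium so that only the 2,3-alkene is oxidised, and the L-(+)-tartrate ligand delivers oxygen to the face that gives the (2S,3S)-epoxide, which fixes both the later ring CH centre and the carbinol centre.

Step 6
Reactants: 9 [(2S,3S)-3-methyl-3-(4-methylpent-3-en-1-yl)oxiran-2-yl]methanol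
Product: 10 (2R,3S)-2-(iodomethyl)-3-methyl-3-(4-methylpent-3-en-1-yl)oxirane
Conditions: PPh3 (1.2 equiv), imidazole (1.3 equiv), I2 (1.15 equiv), Et2O/MeCN (3:1), 0 °C, dark; used promptly
Reagents that add atoms: iodine, II
Why: Appel-type iodination displaces the alkoxyphosphonium group at the primary CH2 by SN2, so neither epoxide carbon is touched (the descriptor at the ring CH changes to R only through the priority rules).

Step 7
Reactants: 7 3,5-dihydroxy-4,4-dimethyl-2-[(2R)-2-methylbutanoyl]-6-(3-methylbut-2-en-1-yl)cyclohexa-2,5-dien-1-one; 10 (2R,3S)-2-(iodomethyl)-3-methyl-3-(4-methylpent-3-en-1-yl)oxirane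
Product: 12 (2R,3aS)-2-[(2S)-2-hydroxy-6-methylhept-5-en-2-yl]-5,5-dimethyl-7-[(2R)-2-methylbutanoyl]-3a-(3-methylbut-2-en-1-yl)-3,3a-dihydro-1-benzofuran-4,6(2H,5H)-dione, via C-alkylated epoxide 11 (not isolated)
Conditions: CsOH·H2O (2.2 equiv), O-allyl-N-(9-anthracenylmethyl)cinchoninium or -cinchonidinium bromide (20 mol%; the pseudoenantiomer that furnishes (3aS)-12), toluene/CH2Cl2 (4:1), −30 °C to rt, dark; then MeOH, aq. NaHCO3, 40 °C, same pot
Reagents that add atoms: none
Why: Proposed new method: the dianion of 7 should attack the CH2–I carbon of 10 through its prenyl-bearing ring carbon (SN2, giving the quaternary carbon of 11), after which the neighbouring enolate oxygen of the vinylogous acid opens the epoxide at its secondary carbon and the epoxide oxygen is released as the tertiary alkoxide; the closest known reaction types are the alkylative dearomatisation of acylphloroglucinols (also under cinchona-derived phase-transfer catalysis) and the C-alkylation/epoxide-opening annulation of cyclic 1,3-diones with epihalohydrin-type electrophiles. The dihydrofuran ring closes in the 5-exo-tet mode. The ring CH centre is set by inversion at the Sharpless-derived epoxide carbon and the carbinol centre is carried over unchanged from the epoxide, so both follow from 9, while the quaternary centre is set by the enolate face that the ion-paired chiral ammonium cation leaves open. The step needs C- over O-alkylation, which the soft iodide and the carbon terminus of the dianion favour, and 5-exo over 6-endo opening, which the basic medium directs to the less substituted epoxide carbon. Closure through the other flanking oxygen is excluded because the ketone next to the gem-dimethyl carbon can no longer enolise once the quaternary carbon is formed. Facial selectivity is the one demand not secured by the substrate itself, so the pseudoenantiomeric salt that proves to be the matched catalyst is the one used.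

**Compound list**

1 | (2R)-2-methylbutanoic acid | CC[C@@H](C)C(=O)O | starting material
2 | (2R)-2-methylbutanoyl chloride | CC[C@@H](C)C(=O)Cl | intermediate
3 | phloroglucinol (benzene-1,3,5-triol) | Oc1cc(O)cc(O)c1 | starting material
4 | (2R)-2-methyl-1-(2,4,6-trihydroxyphenyl)butan-1-one | CC[C@@H](C)C(=O)c1c(O)cc(O)cc1O | intermediate
5 | 3,5-dihydroxy-4,4-dimethyl-2-[(2R)-2-methylbutanoyl]cyclohexa-2,5-dien-1-one | CC[C@@H](C)C(=O)C1=C(O)C(C)(C)C(O)=CC1=O | intermediate
6 | prenyl bromide (1-bromo-3-methylbut-2-ene) | CC(C)=CCBr | starting material
7 | 3,5-dihydroxy-4,4-dimethyl-2-[(2R)-2-methylbutanoyl]-6-(3-methylbut-2-en-1-yl)cyclohexa-2,5-dien-1-one | CC[C@@H](C)C(=O)C1=C(O)C(C)(C)C(O)=C(CC=C(C)C)C1=O | intermediate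
8 | geraniol ((2E)-3,7-dimethylocta-2,6-dien-1-ol) | CC(C)=CCC/C(C)=C/CO | starting material
9 | [(2S,3S)-3-methyl-3-(4-methylpent-3-en-1-yl)oxiran-2-yl]methanol | OC[C@@H]1O[C@@]1(C)CCC=C(C)C | intermediate
10 | (2R,3S)-2-(iodomethyl)-3-methyl-3-(4-methylpent-3-en-1-yl)oxirane | IC[C@@H]1O[C@@]1(C)CCC=C(C)C | intermediate
11 | (4S)-3-hydroxy-6,6-dimethyl-2-[(2R)-2-methylbutanoyl]-4-(3-methylbut-2-en-1-yl)-4-{[(2S,3S)-3-methyl-3-(4-methylpent-3-en-1-yl)oxiran-2-yl]methyl}cyclohex-2-ene-1,5-dione | CC[C@@H](C)C(=O)C1=C(O)[C@](CC=C(C)C)(C[C@@H]2O[C@@]2(C)CCC=C(C)C)C(=O)C(C)(C)C1=O | intermediate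
12 | (2R,3aS)-2-[(2S)-2-hydroxy-6-methylhept-5-en-2-yl]-5,5-dimethyl-7-[(2R)-2-methylbutanoyl]-3a-(3-methylbut-2-en-1-yl)-3,3a-dihydro-1-benzofuran-4,6(2H,5H)-dione | CC[C@@H](C)C(=O)C1=C2O[C@@H]([C@@](C)(O)CCC=C(C)C)C[C@]2(CC=C(C)C)C(=O)C(C)(C)C1=O | target

**Step count and risks**

Total step count: 7. Longest linear sequence: 5 steps (1 → 2 → 4 → 5 → 7 → 12); the branch 8 → 9 → 10 adds 2 steps before the union.

Steps most likely to fail:

1. Step 7 (key step). The hindered, doubly stabilised carbanion may react sluggishly with the non-allylic iodide, so that O-alkylation or decay of the iodide takes over. The ion-paired cation may also discriminate the two enolate faces poorly, so that the epimer at the quaternary carbon forms alongside. The fallback gives up the one-pot, catalyst-controlled cascade for a stepwise sequence of known reaction types. It sets out from 9, which is converted (Tf2O, 2,6-lutidine, CH2Cl2, −78 °C) into [(2S,3S)-3-methyl-3-(4-methylpent-3-en-1-yl)oxiran-2-yl]methyl trifluoromethanesulfonate F1. The dilithium salt of 7 (LiN(SiMe3)2, THF, −78 °C) is C-alkylated with this far more reactive electrophile. The route is rejoined at 11, here isolated and separated by chromatography from its epimer at the quaternary carbon (the two are diastereomers). K2CO3 in MeOH then closes the dihydrofuran ring to 12 in a separate operation. Should 11 cyclise on silica, the separation would be done at the stage of 12.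

2. Step 6. The oxirane may be lost during iodination, either by iodide opening of the activated epoxide or by reductive fragmentation of the epoxy iodide to linalool under excess phosphine and iodide. The fallback sets out from 9 and separates activation from halide introduction. Mesylation (MsCl, Et3N, CH2Cl2, 0 °C) should give [(2S,3S)-3-methyl-3-(4-methylpent-3-en-1-yl)oxiran-2-yl]methyl methanesulfonate F2. Finkelstein exchange (NaI, NaHCO3, acetone, rt) under neutral, phosphine-free conditions then comes back to the route at 10.

3. Step 4. The dianion may be alkylated twice at the same ring carbon, or on oxygen, so that the monoprenyl compound is eroded. The fallback sets out from 5 and replaces the dianion alkylation by a Tsuji–Trost allylation of the neutral vinylogous acid: Pd(PPh3)4 (5 mol%) with commercial 3-methylbut-2-en-1-ol in toluene at 60 °C. The acidic substrate itself should activate the alcohol, the π-prenyl complex of divalent palladium should be attacked at its unsubstituted terminus, and no strong base is present to drive a second alkylation. It comes back to the route at 7 and passes through no new isolated compound.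

**Further compounds**

F1 | step 7 | [(2S,3S)-3-methyl-3-(4-methylpent-3-en-1-yl)oxiran-2-yl]methyl trifluoromethanesulfonate | FC(F)(F)S(=O)(=O)OC[C@@H]1O[C@@]1(C)CCC=C(C)C
F2 | step 6 | [(2S,3S)-3-methyl-3-(4-methylpent-3-en-1-yl)oxiran-2-yl]methyl methanesulfonate | CS(=O)(=O)OC[C@@H]1O[C@@]1(C)CCC=C(C)C
F0 | step 4 | none | none
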